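**Retrosynthetic overview**
- The Ar–CH2 bond of the methylene bridge is cut: aspidinol 6 is the C-nucleophile and the 6-methylidene trione 7, released in the flask from the Mannich base 3, is the electrophile. This mirrors the quinone-methide-type bridging presumed in the biosynthesis of dimeric acylphloroglucinols.
- Enabling feature: C6 of the cyclohexadienone (filicinic) ring lies between the C1 carbonyl and the C5 enol of a cyclic β-triketone, so a CH2NMe2 group on it ionises to an exocyclic enone. The benzene ring of 6 has a single unsubstituted carbon (C5, between C4–OMe and C6–OH, para to C2–OH).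
- 3 comes from 2,4,6-trihydroxyacetophenone by dearomative gem-dimethylation and aminomethylation; 6 comes from 2-methylphloroglucinol by C-butanoylation and 4-O-methylation.
- No ring is constructed: both six-membered rings are bought as phloroglucinols. One is dearomatised to the filicinic ring in step 1, before the union; the other stays aromatic throughout. No protecting group is used.

Key step: step 5

Remark on the chemistry: the target has no stereocentre and is achiral, so no stereocontrol or resolution is needed; the enol tautomer of the SMILES is used throughout.

**Step 1**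
Reactants: 1 2,4,6-trihydroxyacetophenone
Product: 2 acetylfilicinic acid (2-acetyl-3,5-dihydroxy-4,4-dimethylcyclohexa-2,5-dien-1-one)
Conditions: NaOMe (3 equiv), MeI (2.2 equiv), MeOH, 0 °C → rt; then 1 M HCl
Reagents that add atoms: iodomethane, CI
Why: Dearomative C-methylation of an acylphloroglucinol polyanion, in which the second methyl group enters at the already methylated ring carbon and the resulting strongly acidic β-triketone enolate is too weak a nucleophile to be methylated further when MeI is limited; no stereocentre is formed.

**Step 2**
Reactants: 2 acetylfilicinic acid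
Product: 3 2-acetyl-6-[(dimethylamino)methyl]-3,5-dihydroxy-4,4-dimethylcyclohexa-2,5-dien-1-one (Mannich base, expected as the ammonium enolate zwitterion)
Conditions: CH2(NMe2)2 (1.2 equiv), CH2Cl2, 0 °C → rt; add 2 slowly to the aminal, collect the precipitate
Reagents that add atoms: bis(dimethylamino)methane, CN(C)CN(C)C
Why: Mannich aminomethylation at the only ring C–H (C6) of the cyclic β-triketone, by the iminium ion set free when the acidic enol protonates the aminal; the zwitterion should precipitate and is thereby kept from reacting further.

**Step 3**
Reactants: 4 2-methylphloroglucinol (2-methylbenzene-1,3,5-triol)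
Product: 5 1-(2,4,6-trihydroxy-3-methylphenyl)butan-1-one
Conditions: butanoyl chloride (1.1 equiv), AlCl3 (3.5 equiv), PhNO2/CH2Cl2, 0 → 45 °C; then ice/aq. HCl
Reagents that add atoms: butanoyl chloride, CCCC(Cl)=O
Why: Friedel–Crafts acylation of a phloroglucinol, in which the two free ring positions of 4 are equivalent and the first acyl group deactivates the ring against a second acylation.

**Step 4**
Reactants: 5 1-(2,4,6-trihydroxy-3-methylphenyl)butan-1-one
Product: 6 aspidinol (1-(2,6-dihydroxy-4-methoxy-3-methylphenyl)butan-1-one)
Conditions: Me2SO4 (1.0 equiv), K2CO3 (1.0 equiv), acetone, rt → 40 °C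
Reagents that add atoms: dimethyl sulfate, COS(=O)(=O)OC
Why: Williamson O-methylation that should select the 4-OH, which is the most acidic hydroxyl (para to the ketone) and is not held in a hydrogen bond to the ketone oxygen as the 2- and 6-OH groups are.

**Step 5**
Reactants: 3 2-acetyl-6-[(dimethylamino)methyl]-3,5-dihydroxy-4,4-dimethylcyclohexa-2,5-dien-1-one; 6 aspidinol
Product: 8 2-acetyl-6-[(3-butanoyl-2,4-dihydroxy-6-methoxy-5-methylphenyl)methyl]-3,5-dihydroxy-4,4-dimethylcyclohexa-2,5-dien-1-one (target), via methylidene trione 7 (not isolated)
Conditions: 3 (1.0 equiv), 6 (1.2 equiv), 1,4-dioxane, 80 °C, N2; then 1 M HCl work-up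
Reagents that add atoms: none
Why: On warming, the zwitterion 3 should lose dimethylamine by E1cB (the enolate spanning C1–C6–C5 expels the ammonium group of the side chain) to give the exocyclic enone 7, the quinone-methide-type electrophile presumed for biosynthetic methylene bridging; phenol 6, partly as its phenoxide formed by the released amine, attacks the CH2 terminus through C5 and the resulting cyclohexadienone rearomatises. The closest known reaction type is Mannich-base transalkylation, that is, thermal generation of o-quinone methides or 2-methylidene-1,3-diones from Mannich bases of phenols, 4-hydroxycoumarins and cyclic 1,3-diones, followed by Michael/Friedel–Crafts capture by electron-rich phenols. No ring is closed and no stereocentre is formed. The step needs cross- rather than homo-coupling and C- rather than O-alkylation: 3 has no free ring carbon and cannot act as a C-nucleophile, 6 has one free ring carbon only, and O-adducts are reversible whereas C-alkylation ends in irreversible rearomatisation. The released amine should be held as the salt of the strongly acidic triketone enol of 8, which keeps the medium near neutral and limits retro-Michael scrambling of the bridge.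

**Compound list**
1 | 2,4,6-trihydroxyacetophenone | CC(=O)c1c(O)cc(O)cc1O | starting material
2 | acetylfilicinic acid (2-acetyl-3,5-dihydroxy-4,4-dimethylcyclohexa-2,5-dien-1-one) | CC(=O)C1=C(O)C(C)(C)C(O)=CC1=O | intermediate
3 | 2-acetyl-6-[(dimethylamino)methyl]-3,5-dihydroxy-4,4-dimethylcyclohexa-2,5-dien-1-one | CC(=O)C1=C(O)C(C)(C)C(O)=C(CN(C)C)C1=O | intermediate
4 | 2-methylphloroglucinol (2-methylbenzene-1,3,5-triol) | Cc1c(O)cc(O)cc1O | starting material
5 | 1-(2,4,6-trihydroxy-3-methylphenyl)butan-1-one | CCCC(=O)c1c(O)cc(O)c(C)c1O | intermediate
6 | aspidinol (1-(2,6-dihydroxy-4-methoxy-3-methylphenyl)butan-1-one) | CCCC(=O)c1c(O)cc(OC)c(C)c1O | intermediate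
7 | 2-acetyl-3-hydroxy-4,4-dimethyl-6-methylidenecyclohex-2-ene-1,5-dione | C=C1C(=O)C(C)(C)C(O)=C(C(C)=O)C1=O | intermediate
8 | 2-acetyl-6-[(3-butanoyl-2,4-dihydroxy-6-methoxy-5-methylphenyl)methyl]-3,5-dihydroxy-4,4-dimethylcyclohexa-2,5-dien-1-one | CCCC(=O)c1c(O)c(C)c(OC)c(CC2=C(O)C(C)(C)C(O)=C(C(C)=O)C2=O)c1O | target

**Step count**
Total: 5 steps. Longest linear sequence: 3 steps (steps 1, 2, 5 from 1; equally steps 3, 4, 5 from 4).

**Steps most likely to fail**

Step 5. The amine lost in the elimination could promote reversible retro-Michael cleavage of the new bridge, which would scramble the halves into symmetric dimers; the enone 7 could also self-condense if amine loss outpaces capture. The fallback reverses the polarity and forms the other C–C bond of the bridge. It sets out from 6, which is aminomethylated at C5 with bis(dimethylamino)methane in dioxane to the phenolic Mannich base 1-{3-[(dimethylamino)methyl]-2,6-dihydroxy-4-methoxy-5-methylphenyl}butan-1-one F1. Heating F1 with 2 in dioxane at 90–100 °C should release the aspidinol o-quinone methide 2-butanoyl-3-hydroxy-5-methoxy-4-methyl-6-methylidenecyclohexa-2,4-dien-1-one F2, which the enol carbon C6 of 2 captures in a Michael addition, and the route is rejoined at 8.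

Step 1. Methylation may not stop at the geminal stage and may also go to the second ring carbon, giving mixtures of mono-, di-, tri- and tetramethylated products that are hard to separate. The fallback blocks the second ring carbon. It sets out from 1, which is C-acetylated (Ac2O, BF3·OEt2) to 2,4-diacetylphloroglucinol F3. F3 has a single free ring carbon, so NaOMe/MeI can only give 2,4-diacetyl-3,5-dihydroxy-6,6-dimethylcyclohexa-2,4-dien-1-one F4. Controlled acid deacylation of F4 (aqueous H2SO4, warm) removes one of the two equivalent acetyl groups, and the route is rejoined at 2.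

Step 4. Site selectivity among the three hydroxyl groups may be incomplete, and over-methylation may occur. The fallback replaces selective mono-methylation by exhaustive methylation and chelation-directed demethylation. It sets out from 5, which is fully methylated (excess Me2SO4, K2CO3, acetone, reflux) to 1-(2,4,6-trimethoxy-3-methylphenyl)butan-1-one F5. BCl3 (excess, CH2Cl2, 0 °C → rt) should then cleave only the two methoxy groups ortho to the ketone, through the boron chelate, leaving the 4-OMe, and the route is rejoined at 6.

**Further compounds**
F1 | step 5 | 1-{3-[(dimethylamino)methyl]-2,6-dihydroxy-4-methoxy-5-methylphenyl}butan-1-one | CCCC(=O)c1c(O)c(C)c(OC)c(CN(C)C)c1O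
F2 | step 5 | 2-butanoyl-3-hydroxy-5-methoxy-4-methyl-6-methylidenecyclohexa-2,4-dien-1-one | CCCC(=O)C1=C(O)C(C)=C(OC)C(=C)C1=O
F3 | step 1 | 2,4-diacetylphloroglucinol | CC(=O)c1c(O)cc(O)c(C(C)=O)c1O
F4 | step 1 | 2,4-diacetyl-3,5-dihydroxy-6,6-dimethylcyclohexa-2,4-dien-1-one | CC(=O)C1=C(O)C(C)(C)C(=O)C(C(C)=O)=C1O
F5 | step 4 | 1-(2,4,6-trimethoxy-3-methylphenyl)butan-1-one | CCCC(=O)c1c(OC)cc(OC)c(C)c1OC
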